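## Retrosynthetic overview

1. Target 30 ⇐ 29 (three MOM ethers removed) ⇐ 28 by a ring-expanding α-ketol 1,2-shift: C2 migrates from the carbinol carbon to the formyl carbon, turning a 3-hydroxy-2,3-dihydrobenzofuran-3-carbaldehyde into the 3-hydroxychroman-4-one (ring C).
2. 28 ⇐ epoxy aldehyde 26 (an ortho phenoxide opens the epoxide and closes the dihydrofuran ring) ⇐ Sharpless epoxidation of Z allylic alcohol 24, which sets both stereocentres.
3. 24 ⇐ Suzuki coupling of ring B boronate 23 with ring A vinyl iodide 11 (aryl Grignard + prop-2-yn-1-ol, anti-carbomagnesiation, iodination).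
4. Ring A comes from resorcinol (third oxygen by C–H borylation/oxidation). Ring B comes from catechol (ortho-lithiation to ArCH2Cl, geranyl chain by methylalumination of a C8 enyne and Pd coupling, boronate by a second C–H borylation).
5. Ring order: benzene rings A and B are bought; the dihydrofuran ring forms in step 12 and is expanded to pyranone ring C in step 13.

Abbreviations: MOM = CH3OCH2 (MOMO = methoxymethoxy); TIPS = triisopropylsilyl (TIPSO = triisopropylsilyloxy); geranyl = (2E)-3,7-dimethylocta-2,6-dien-1-yl; pin = pinacolato.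

## Route

Step 1
Reactants: 1 resorcinol (benzene-1,3-diol)
Product: 2 1,3-bis(TIPSO)benzene
Conditions: TIPSCl (2.2 equiv), imidazole, DMF, rt
Reagents that add atoms: triisopropylsilyl chloride, CC(C)[Si](Cl)(C(C)C)C(C)C
Why: Imidazole-promoted O-silylation of both phenols gives bulky silyl ethers that survive organolithium, Grignard and aqueous base, shield their ortho C–H bonds in the borylation and are not ortho-directing.

Step 2
Reactants: 2 1,3-bis(TIPSO)benzene
Product: 4 3,5-bis(TIPSO)phenol, via aryl pinacol boronate 3 (not isolated)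
Conditions: [Ir(OMe)(cod)]2 (1 mol%), dtbpy (2 mol%), B2pin2 (1.0 equiv), THF, 80 °C; then KHSO5 (as 2KHSO5·KHSO4·K2SO4), acetone/H2O, 0 °C
Reagents that add atoms: potassium peroxymonosulfate, [K+].[O-]S(=O)(=O)OO
Why: Sterically controlled iridium-catalysed aromatic C–H borylation takes the only C–H not flanked by a silyloxy group (C5), and oxidation of the boronate in the same flask (aryl shift from boron to oxygen) gives the 1,3,5-trioxygenated ring.

Step 3
Reactants: 4 3,5-bis(TIPSO)phenol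
Product: 5 1-(MOMO)-3,5-bis(TIPSO)benzene
Conditions: MOMCl, iPr2NEt, CH2Cl2, 0 °C → rt
Reagents that add atoms: chloromethyl methyl ether, COCCl
Why: O-alkylation of the phenol installs the single acetal-type ortho-directing group of ring A, leaving the future O1 and O7 as fluoride-labile silyl ethers.

Step 4
Reactants: 5 1-(MOMO)-3,5-bis(TIPSO)benzene; 6 prop-2-yn-1-ol
Product: 11 (2Z)-3-iodo-2-[2-(MOMO)-4,6-bis(TIPSO)phenyl]prop-2-en-1-ol, via bromomagnesium propynolate 7 (not isolated), via aryllithium 8 (not isolated), via arylmagnesium bromide 9 (not isolated), via alkenylmagnesium chelate 10 (not isolated)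
Conditions: 6, EtMgBr (1.0 equiv), THF, 0 °C; separately 5, s-BuLi, TMEDA, THF, −78 °C, then MgBr2·OEt2, → 0 °C; combine, CuI (15 mol%), rt → 40 °C; then I2, −40 → 0 °C; H2O
Reagents that add atoms: iodine, II
Why: Directed ortho-metalation next to OMOM, then copper-catalysed anti-carbomagnesiation of the propargylic alkoxide, puts the aryl group on C2 and magnesium on C3 cis to the CH2O (five-membered chelate), and iodinolysis with retention gives the Z vinyl iodide.

Step 5
Reactants: 12 catechol (benzene-1,2-diol)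
Product: 13 1,2-bis(MOMO)benzene
Conditions: MOMCl (2.4 equiv), iPr2NEt, CH2Cl2, 0 °C → rt
Reagents that add atoms: chloromethyl methyl ether, COCCl
Why: Double O-alkylation gives MOM ethers that direct the next lithiation and are removed last under mild acid.

Step 6
Reactants: 13 1,2-bis(MOMO)benzene
Product: 17 1-(chloromethyl)-2,3-bis(MOMO)benzene, via aryllithium 14 (not isolated), via lithium benzyl alkoxide 15 (not isolated), via benzyl mesylate 16 (not isolated)
Conditions: n-BuLi, TMEDA, THF, 0 °C; (CH2O)n, 0 °C → rt; then MsCl, −20 °C → rt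
Reagents that add atoms: formaldehyde (from paraformaldehyde), C=O; methanesulfonyl chloride, CS(=O)(=O)Cl
Why: Directed ortho-metalation at C3, hydroxymethylation, then in-flask mesylation and SN2 displacement by the LiCl so formed give the benzylic chloride in one operation.

Step 7
Reactants: 18 5-bromo-2-methylpent-2-ene; 19 lithium acetylide–ethane-1,2-diamine complex
Product: 20 6-methylhept-5-en-1-yne
Conditions: DMSO, 10 °C → rt
Reagents that add atoms: none
Why: SN2 alkylation of the acetylide by the primary homoallylic bromide gives the C8 enyne.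

Step 8
Reactants: 20 6-methylhept-5-en-1-yne; 17 1-(chloromethyl)-2,3-bis(MOMO)benzene
Product: 22 1-geranyl-2,3-bis(MOMO)benzene, via alkenyl dimethylalane 21 (not isolated)
Conditions: AlMe3 (2 equiv), Cp2ZrCl2 (20 mol%), (CH2Cl)2, rt; evaporate excess AlMe3; then 17, Pd(PPh3)4 (5 mol%), THF, rt
Reagents that add atoms: trimethylaluminium, C[Al](C)C
Why: Negishi zirconium-catalysed methylalumination adds CH3 and Al syn across the terminal alkyne (methyl to the internal carbon), fixing the E trisubstituted alkene, and palladium-catalysed coupling of the alkenylalane with the benzylic chloride proceeds with retention.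

Step 9
Reactants: 22 1-geranyl-2,3-bis(MOMO)benzene; 11 (2Z)-3-iodo-2-[2-(MOMO)-4,6-bis(TIPSO)phenyl]prop-2-en-1-ol
Product: 24 (2Z)-3-[3-geranyl-4,5-bis(MOMO)phenyl]-2-[2-(MOMO)-4,6-bis(TIPSO)phenyl]prop-2-en-1-ol, via aryl pinacol boronate 23 (not isolated)
Conditions: [Ir(OMe)(cod)]2 (1.5 mol%), dtbpy (3 mol%), B2pin2 (1.0 equiv), THF, 60 °C; then 11, Pd(dppf)Cl2 (5 mol%), K3PO4, H2O, 60 °C
Reagents that add atoms: none
Why: Iridium-catalysed C–H borylation of the 1,2,3-trisubstituted ring occurs only at the unhindered C5 (para to the central oxygen, trisubstituted alkenes being spectators), and Suzuki–Miyaura coupling with the vinyl iodide retains the Z geometry.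

Step 10
Reactants: 24 (2Z)-3-[3-geranyl-4,5-bis(MOMO)phenyl]-2-[2-(MOMO)-4,6-bis(TIPSO)phenyl]prop-2-en-1-ol
Product: 25 [(2R,3S)-3-[3-geranyl-4,5-bis(MOMO)phenyl]-2-[2-(MOMO)-4,6-bis(TIPSO)phenyl]oxiran-2-yl]methanol
Conditions: Ti(OiPr)4 (1.0 equiv), D-(−)-diisopropyl tartrate (1.2 equiv), t-BuOOH (2 equiv, decane), 4 Å MS, CH2Cl2, −20 °C
Reagents that add atoms: tert-butyl hydroperoxide, CC(C)(C)OO
Why: Sharpless asymmetric epoxidation is directed by the allylic hydroxyl, so the geranyl alkenes are untouched, and the D-(−)-tartrate complex delivers oxygen to the face that gives the (2R,3S) epoxide, setting the benzylic C–O centre and the quaternary carbon in one event.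

Step 11
Reactants: 25 [(2R,3S)-3-[3-geranyl-4,5-bis(MOMO)phenyl]-2-[2-(MOMO)-4,6-bis(TIPSO)phenyl]oxiran-2-yl]methanol
Product: 26 (2S,3S)-3-[3-geranyl-4,5-bis(MOMO)phenyl]-2-[2-(MOMO)-4,6-bis(TIPSO)phenyl]oxirane-2-carbaldehyde
Conditions: Dess–Martin periodinane, NaHCO3, CH2Cl2, 0 °C → rt
Reagents that add atoms: none
Why: Buffered Dess–Martin oxidation of the primary alcohol gives an epoxy aldehyde whose α-carbon is quaternary, so it cannot enolise or epimerise (the descriptor changes only through CIP priorities).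

Step 12
Reactants: 26 (2S,3S)-3-[3-geranyl-4,5-bis(MOMO)phenyl]-2-[2-(MOMO)-4,6-bis(TIPSO)phenyl]oxirane-2-carbaldehyde
Product: 28 (2R,3S)-2-[3-geranyl-4,5-bis(MOMO)phenyl]-3,6-dihydroxy-4-(MOMO)-2,3-dihydro-1-benzofuran-3-carbaldehyde, via diphenol epoxy aldehyde 27 (not isolated)
Conditions: Bu4NF (2.2 equiv), THF, −20 → 0 °C; then AcOH
Reagents that add atoms: none
Why: Fluoride removes both aryl silyl ethers and the ortho phenoxide opens the epoxide intramolecularly at the benzylic carbon (SN2, the only epoxide carbon it can reach), inverting it to C2 (R), while the quaternary carbon keeps its oxygen and configuration as the tertiary alcohol (3S).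

Step 13
Reactants: 28 (2R,3S)-2-[3-geranyl-4,5-bis(MOMO)phenyl]-3,6-dihydroxy-4-(MOMO)-2,3-dihydro-1-benzofuran-3-carbaldehyde
Product: 29 (2R,3R)-2-[3-geranyl-4,5-bis(MOMO)phenyl]-3,7-dihydroxy-5-(MOMO)-2,3-dihydro-4H-chromen-4-one
Conditions: Zn(OTf)2 (20 mol%), iPr2NEt (40 mol%), 4 Å MS, toluene, 0 °C → rt
Reagents that add atoms: none
Why: Proposed new method: a zinc-chelated ring-expanding α-ketol (acyloin) rearrangement of a 3-hydroxy-2,3-dihydrobenzofuran-3-carbaldehyde, in which divalent zinc binds the tertiary alkoxide and the formyl oxygen in a five-membered chelate and the C2–C3 bond (C2 is benzylic and carries O1, hence the best migrating group) shifts suprafacially to the formyl carbon with retention at C2 (R); the carbinol carbon becomes the C4 aryl ketone and the formyl carbon becomes C3, whose R configuration (trans to the aryl group, also the thermodynamic arrangement of this epimerisable α-hydroxy ketone) follows from the chelate geometry and the (3S) carbinol; the driving force is aldehyde → conjugated aryl ketone plus five- to six-ring expansion, and the closest known reactions are Lewis-acid- or base-promoted α-ketol ring expansions of 1-acyl- and 1-formylcycloalkanols (steroid D-homoannulation, cyclobutanol to 2-hydroxycyclopentanone shifts), not yet shown for a benzofuranol going to a flavanonol.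

Step 14
Reactants: 29 (2R,3R)-2-[3-geranyl-4,5-bis(MOMO)phenyl]-3,7-dihydroxy-5-(MOMO)-2,3-dihydro-4H-chromen-4-one
Product: 30 (2R,3R)-2-(3-geranyl-4,5-dihydroxyphenyl)-3,5,7-trihydroxy-2,3-dihydro-4H-chromen-4-one (CNP0153097.1)
Conditions: HCl (3 M aq.), MeOH, 40 °C
Reagents that add atoms: none
Why: Acid-catalysed acetal exchange removes the three MOM ethers under conditions mild enough for the ortho-geranyl phenol, and the 2,3-trans arrangement already present is the thermodynamic one, so neither stereocentre is disturbed.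

## Compound list

1 | resorcinol (benzene-1,3-diol) | Oc1cccc(O)c1 | starting material
2 | 1,3-bis[(triisopropylsilyl)oxy]benzene | c1cc(O[Si](C(C)C)(C(C)C)C(C)C)cc(O[Si](C(C)C)(C(C)C)C(C)C)c1 | intermediate
3 | 2-{3,5-bis[(triisopropylsilyl)oxy]phenyl}-4,4,5,5-tetramethyl-1,3,2-dioxaborolane | CC1(C)OB(OC1(C)C)c1cc(O[Si](C(C)C)(C(C)C)C(C)C)cc(O[Si](C(C)C)(C(C)C)C(C)C)c1 | intermediate
4 | 3,5-bis[(triisopropylsilyl)oxy]phenol | Oc1cc(O[Si](C(C)C)(C(C)C)C(C)C)cc(O[Si](C(C)C)(C(C)C)C(C)C)c1 | intermediate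
5 | 1-(methoxymethoxy)-3,5-bis[(triisopropylsilyl)oxy]benzene | COCOc1cc(O[Si](C(C)C)(C(C)C)C(C)C)cc(O[Si](C(C)C)(C(C)C)C(C)C)c1 | intermediate
6 | prop-2-yn-1-ol | C#CCO | starting material
7 | bromomagnesium prop-2-yn-1-olate | C#CCO[Mg]Br | intermediate
8 | {2-(methoxymethoxy)-4,6-bis[(triisopropylsilyl)oxy]phenyl}lithium | [Li]c1c(OCOC)cc(O[Si](C(C)C)(C(C)C)C(C)C)cc1O[Si](C(C)C)(C(C)C)C(C)C | intermediate
9 | bromo{2-(methoxymethoxy)-4,6-bis[(triisopropylsilyl)oxy]phenyl}magnesium | Br[Mg]c1c(OCOC)cc(O[Si](C(C)C)(C(C)C)C(C)C)cc1O[Si](C(C)C)(C(C)C)C(C)C | intermediate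
10 | bromo[(1Z)-3-[(bromomagnesio)oxy]-2-{2-(methoxymethoxy)-4,6-bis[(triisopropylsilyl)oxy]phenyl}prop-1-en-1-yl]magnesium | Br[Mg]OC/C(=C\[Mg]Br)c1c(OCOC)cc(O[Si](C(C)C)(C(C)C)C(C)C)cc1O[Si](C(C)C)(C(C)C)C(C)C | intermediate
11 | (2Z)-3-iodo-2-{2-(methoxymethoxy)-4,6-bis[(triisopropylsilyl)oxy]phenyl}prop-2-en-1-ol | OC/C(=C\I)c1c(OCOC)cc(O[Si](C(C)C)(C(C)C)C(C)C)cc1O[Si](C(C)C)(C(C)C)C(C)C | intermediate
12 | catechol (benzene-1,2-diol) | Oc1ccccc1O | starting material
13 | 1,2-bis(methoxymethoxy)benzene | COCOc1ccccc1OCOC | intermediate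
14 | [2,3-bis(methoxymethoxy)phenyl]lithium | [Li]c1cccc(OCOC)c1OCOC | intermediate
15 | lithium [2,3-bis(methoxymethoxy)phenyl]methanolate | [Li]OCc1cccc(OCOC)c1OCOC | intermediate
16 | [2,3-bis(methoxymethoxy)phenyl]methyl methanesulfonate | CS(=O)(=O)OCc1cccc(OCOC)c1OCOC | intermediate
17 | 1-(chloromethyl)-2,3-bis(methoxymethoxy)benzene | ClCc1cccc(OCOC)c1OCOC | intermediate
18 | 5-bromo-2-methylpent-2-ene | CC(C)=CCCBr | starting material
19 | lithium acetylide–ethane-1,2-diamine complex | [Li]C#C.NCCN | starting material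
20 | 6-methylhept-5-en-1-yne | CC(C)=CCCC#C | intermediate
21 | [(1E)-2,6-dimethylhepta-1,5-dien-1-yl]dimethylalane | C[Al](C)/C=C(\C)CCC=C(C)C | intermediate
22 | 1-[(2E)-3,7-dimethylocta-2,6-dien-1-yl]-2,3-bis(methoxymethoxy)benzene | COCOc1cccc(C/C=C(\C)CCC=C(C)C)c1OCOC | intermediate
23 | 2-{3-[(2E)-3,7-dimethylocta-2,6-dien-1-yl]-4,5-bis(methoxymethoxy)phenyl}-4,4,5,5-tetramethyl-1,3,2-dioxaborolane | CC1(C)OB(OC1(C)C)c1cc(OCOC)c(OCOC)c(C/C=C(\C)CCC=C(C)C)c1 | intermediate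
24 | (2Z)-3-{3-[(2E)-3,7-dimethylocta-2,6-dien-1-yl]-4,5-bis(methoxymethoxy)phenyl}-2-{2-(methoxymethoxy)-4,6-bis[(triisopropylsilyl)oxy]phenyl}prop-2-en-1-ol | OC/C(=C\c1cc(OCOC)c(OCOC)c(C/C=C(\C)CCC=C(C)C)c1)c1c(OCOC)cc(O[Si](C(C)C)(C(C)C)C(C)C)cc1O[Si](C(C)C)(C(C)C)C(C)C | intermediate
25 | [(2R,3S)-3-{3-[(2E)-3,7-dimethylocta-2,6-dien-1-yl]-4,5-bis(methoxymethoxy)phenyl}-2-{2-(methoxymethoxy)-4,6-bis[(triisopropylsilyl)oxy]phenyl}oxiran-2-yl]methanol | OC[C@]1(O[C@H]1c1cc(OCOC)c(OCOC)c(C/C=C(\C)CCC=C(C)C)c1)c1c(OCOC)cc(O[Si](C(C)C)(C(C)C)C(C)C)cc1O[Si](C(C)C)(C(C)C)C(C)C | intermediate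
26 | (2S,3S)-3-{3-[(2E)-3,7-dimethylocta-2,6-dien-1-yl]-4,5-bis(methoxymethoxy)phenyl}-2-{2-(methoxymethoxy)-4,6-bis[(triisopropylsilyl)oxy]phenyl}oxirane-2-carbaldehyde | O=C[C@]1(O[C@H]1c1cc(OCOC)c(OCOC)c(C/C=C(\C)CCC=C(C)C)c1)c1c(OCOC)cc(O[Si](C(C)C)(C(C)C)C(C)C)cc1O[Si](C(C)C)(C(C)C)C(C)C | intermediate
27 | (2S,3S)-2-[2,4-dihydroxy-6-(methoxymethoxy)phenyl]-3-{3-[(2E)-3,7-dimethylocta-2,6-dien-1-yl]-4,5-bis(methoxymethoxy)phenyl}oxirane-2-carbaldehyde (present as its tetrabutylammonium phenoxide) | O=C[C@]1(O[C@H]1c1cc(OCOC)c(OCOC)c(C/C=C(\C)CCC=C(C)C)c1)c1c(OCOC)cc(O)cc1O | intermediate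
28 | (2R,3S)-2-{3-[(2E)-3,7-dimethylocta-2,6-dien-1-yl]-4,5-bis(methoxymethoxy)phenyl}-3,6-dihydroxy-4-(methoxymethoxy)-2,3-dihydro-1-benzofuran-3-carbaldehyde | O=C[C@]1(O)c2c(OCOC)cc(O)cc2O[C@@H]1c1cc(OCOC)c(OCOC)c(C/C=C(\C)CCC=C(C)C)c1 | intermediate
29 | (2R,3R)-2-{3-[(2E)-3,7-dimethylocta-2,6-dien-1-yl]-4,5-bis(methoxymethoxy)phenyl}-3,7-dihydroxy-5-(methoxymethoxy)-2,3-dihydro-4H-chromen-4-one | CC(C)=CCC/C(C)=C/Cc1cc([C@H]2Oc3cc(O)cc(OCOC)c3C(=O)[C@@H]2O)cc(OCOC)c1OCOC | intermediate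
30 | (2R,3R)-2-{3-[(2E)-3,7-dimethylocta-2,6-dien-1-yl]-4,5-dihydroxyphenyl}-3,5,7-trihydroxy-2,3-dihydro-4H-chromen-4-one | CC(C)=CCC/C(C)=C/Cc1cc([C@H]2Oc3cc(O)cc(O)c3C(=O)[C@@H]2O)cc(O)c1O | target

## Step count and risks

Total: 14 steps. Longest linear sequence: 10 steps (1, 2, 3, 4, 9, 10, 11, 12, 13, 14, from resorcinol); the catechol branch is 9.

The three steps most likely to fail:

**Step 4 (carbomagnesiation with a 2,6-dioxygenated aryl Grignard).** The nucleophile is hindered (ortho OTIPS and OMOM) and may add slowly or suffer silyl migration. The fallback sets out from 5, 6 and 22 and returns at 24; it reverses the order of bond formation and makes both C–C bonds by palladium cross-coupling. Iodine monobromide is added anti across 6 (CH2Cl2, −20 °C) to give (2E)-2-bromo-3-iodoprop-2-en-1-ol F1. Boronate 23, made from 22 as in step 9, is coupled selectively at the C–I bond (Pd(PPh3)4, K3PO4, THF/H2O, rt) to give (2E)-2-bromo-3-[3-geranyl-4,5-bis(MOMO)phenyl]prop-2-en-1-ol F2. Aryllithium 8 from 5 is transmetalated with ZnCl2 to chloro[2-(MOMO)-4,6-bis(TIPSO)phenyl]zinc F3, which undergoes Negishi coupling with F2 (Pd2(dba)3, SPhos, THF, 50 °C) with retention to give 24.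

**Step 12 (phenoxide opening of the epoxy aldehyde).** The 5-endo attack on an electron-rich aryl epoxide may be slow or lose stereochemical fidelity, and the α-oxido aldehyde may rearrange prematurely under base. The fallback sets out from 25 and returns at 28; it closes the ring at the alcohol oxidation level under a Lewis-acid template and oxidises afterwards. Desilylation of 25 (Bu4NF buffered with AcOH, THF, 0 °C) gives [(2R,3S)-2-[2,4-dihydroxy-6-(MOMO)phenyl]-3-[3-geranyl-4,5-bis(MOMO)phenyl]oxiran-2-yl]methanol F4. Ti(OiPr)4 (1.5 equiv, CH2Cl2, rt) binds the epoxy alcohol and directs the ortho phenol to the benzylic carbon with inversion, giving (2R,3R)-2-[3-geranyl-4,5-bis(MOMO)phenyl]-3-(hydroxymethyl)-4-(MOMO)-2,3-dihydro-1-benzofuran-3,6-diol F5. Oxidation of the primary alcohol (SO3·pyridine, DMSO, iPr2NEt, 0 °C) then gives 28.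

**Step 13 (the new ring expansion).** Possible failures are dehydration of 28 to the 2-aryl-3-formylbenzofuran, competing migration of the aryl carbon, or poor control at C3. The fallback uses known flavonoid chemistry, sets out from 5 and 22 and returns at 30.
- Aryllithium 8 (from 5 as in step 4) is acylated with N-methoxy-N-methylacetamide to give 1-[2-(MOMO)-4,6-bis(TIPSO)phenyl]ethan-1-one F6.
- The MOM ether ortho to the carbonyl is cleaved (HCl cat., MeOH, 0 °C) to give 1-[2-hydroxy-4,6-bis(TIPSO)phenyl]ethan-1-one F7.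
- Condensation with Me2NCH(OMe)2 (toluene, 90 °C) and acid-catalysed cyclisation (TsOH cat.) give 5,7-bis(TIPSO)-4H-chromen-4-one F8.
- Boronate 23 (from 22 as in step 9) is added to F8 by enantioselective rhodium-catalysed 1,4-addition ([RhCl(C2H4)2]2, chiral diene ligand, KOH, dioxane/H2O) to give (2S)-2-[3-geranyl-4,5-bis(MOMO)phenyl]-5,7-bis(TIPSO)-2,3-dihydro-4H-chromen-4-one F9.
- The potassium enolate (KN(SiMe3)2, THF, −78 °C) is hydroxylated with 3-phenyl-2-(phenylsulfonyl)oxaziridine trans to the aryl group to give (2R,3R)-2-[3-geranyl-4,5-bis(MOMO)phenyl]-3-hydroxy-5,7-bis(TIPSO)-2,3-dihydro-4H-chromen-4-one F10.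
- Bu4NF/AcOH followed by HCl/MeOH removes the silyl and MOM groups to give 30.

Further compounds
F1 | step 4 | (2E)-2-bromo-3-iodoprop-2-en-1-ol | OC/C(Br)=C\I
F2 | step 4 | (2E)-2-bromo-3-{3-[(2E)-3,7-dimethylocta-2,6-dien-1-yl]-4,5-bis(methoxymethoxy)phenyl}prop-2-en-1-ol | OC/C(Br)=C\c1cc(OCOC)c(OCOC)c(C/C=C(\C)CCC=C(C)C)c1
F3 | step 4 | chloro{2-(methoxymethoxy)-4,6-bis[(triisopropylsilyl)oxy]phenyl}zinc | Cl[Zn]c1c(OCOC)cc(O[Si](C(C)C)(C(C)C)C(C)C)cc1O[Si](C(C)C)(C(C)C)C(C)C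
F4 | step 12 | [(2R,3S)-2-[2,4-dihydroxy-6-(methoxymethoxy)phenyl]-3-{3-[(2E)-3,7-dimethylocta-2,6-dien-1-yl]-4,5-bis(methoxymethoxy)phenyl}oxiran-2-yl]methanol | OC[C@]1(O[C@H]1c1cc(OCOC)c(OCOC)c(C/C=C(\C)CCC=C(C)C)c1)c1c(OCOC)cc(O)cc1O
F5 | step 12 | (2R,3R)-2-{3-[(2E)-3,7-dimethylocta-2,6-dien-1-yl]-4,5-bis(methoxymethoxy)phenyl}-3-(hydroxymethyl)-4-(methoxymethoxy)-2,3-dihydro-1-benzofuran-3,6-diol | OC[C@]1(O)c2c(OCOC)cc(O)cc2O[C@@H]1c1cc(OCOC)c(OCOC)c(C/C=C(\C)CCC=C(C)C)c1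
F6 | step 13 | 1-{2-(methoxymethoxy)-4,6-bis[(triisopropylsilyl)oxy]phenyl}ethan-1-one | CC(=O)c1c(OCOC)cc(O[Si](C(C)C)(C(C)C)C(C)C)cc1O[Si](C(C)C)(C(C)C)C(C)C
F7 | step 13 | 1-{2-hydroxy-4,6-bis[(triisopropylsilyl)oxy]phenyl}ethan-1-one | CC(=O)c1c(O)cc(O[Si](C(C)C)(C(C)C)C(C)C)cc1O[Si](C(C)C)(C(C)C)C(C)C
F8 | step 13 | 5,7-bis[(triisopropylsilyl)oxy]-4H-chromen-4-one | O=c1ccoc2cc(O[Si](C(C)C)(C(C)C)C(C)C)cc(O[Si](C(C)C)(C(C)C)C(C)C)c12
F9 | step 13 | (2S)-2-{3-[(2E)-3,7-dimethylocta-2,6-dien-1-yl]-4,5-bis(methoxymethoxy)phenyl}-5,7-bis[(triisopropylsilyl)oxy]-2,3-dihydro-4H-chromen-4-one | CC(C)=CCC/C(C)=C/Cc1cc([C@H]2Oc3cc(O[Si](C(C)C)(C(C)C)C(C)C)cc(O[Si](C(C)C)(C(C)C)C(C)C)c3C(=O)C2)cc(OCOC)c1OCOC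
F10 | step 13 | (2R,3R)-2-{3-[(2E)-3,7-dimethylocta-2,6-dien-1-yl]-4,5-bis(methoxymethoxy)phenyl}-3-hydroxy-5,7-bis[(triisopropylsilyl)oxy]-2,3-dihydro-4H-chromen-4-one | CC(C)=CCC/C(C)=C/Cc1cc([C@H]2Oc3cc(O[Si](C(C)C)(C(C)C)C(C)C)cc(O[Si](C(C)C)(C(C)C)C(C)C)c3C(=O)[C@@H]2O)cc(OCOC)c1OCOC
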